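## Retrosynthetic overview

1. The hydroperoxide is unmasked last from a 2-methoxyprop-2-yl peroxyketal; the cross-conjugated dienone is cut at both C–C(=O) bonds (carbonylative Stille coupling of a ring-bound 1-iodovinyl group, CO and an E-vinylstannane carrying the masked peroxide).
2. The cis-epoxy ketone comes from the enone by 1,2-reduction, hydroxyl-directed epoxidation and re-oxidation; the tiglate comes from enolate hydroxylation/acylation trans to the side-chain carbon.
3. The cyclohexenone is made by a two-carbon ring expansion of a prochiral 3-substituted cyclobutanone with propyne; this desymmetrisation sets the first stereocenter, which controls all the others.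
4. The cyclobutanone comes from 3-oxocyclobutane-1-carboxylic acid and (1-bromoethenyl)trimethylsilane by decarboxylative alkenylation; the vinylsilane is the latent 1-iodovinyl group.
5. Ring order: cyclobutanone (bought) → cyclohexenone (ring expansion) → oxirane.

Assumption: CO, H2O2, tBuOOH, N-iodosuccinimide, the oxaziridine, Bu3SnH and 2-methoxypropene are treated as reagents rather than numbered starting materials, and the antipode of the chiral carbene ligand that gives the (R)-cyclohexenone is used.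

Ring numbering used in the comments: C1 ketone carbon, C2 methyl-bearing carbon, C3 second epoxide carbon, C4 CH2, C5 side-chain carbon, C6 ester-bearing carbon.

## Route

Step 1
Reactants: 1 3-oxocyclobutane-1-carboxylic acid; 2 (1-bromoethenyl)trimethylsilane
Product: 3 3-[1-(trimethylsilyl)ethenyl]cyclobutan-1-one
Conditions: Ir[dF(CF3)ppy]2(dtbbpy)PF6 (1 mol%), NiCl2·glyme (10 mol%), 4,4'-di-tert-butyl-2,2'-bipyridine (15 mol%), Cs2CO3 (1.5 equiv), DMSO, blue LEDs, 25 °C
Reagents that add atoms: none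
Why: Metallaphotoredox decarboxylative alkenylation: photo-oxidation of the caesium carboxylate releases CO2 and a 3-oxocyclobutyl radical that the nickel catalyst couples with the vinyl bromide; the product is achiral, so no stereocenter is set.

Step 2
Reactants: 3 3-[1-(trimethylsilyl)ethenyl]cyclobutan-1-one; 4 propyne
Product: 5 (5R)-2-methyl-5-[1-(trimethylsilyl)ethenyl]cyclohex-2-en-1-one
Conditions: Ni(cod)2 (10 mol%), chiral carbene L* (12 mol%, from its imidazolium chloride and KOtBu), propyne (3 equiv, 1 M in THF, added over 6 h), toluene, 30 °C; L* = C2-symmetric acenaphtho-fused imidazol-2-ylidene bearing a 2,6-bis(1-phenylethyl)-4-methylphenyl group on each nitrogen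
Reagents that add atoms: none
Why: Proposed new method: a zerovalent nickel complex of the bulky chiral carbene should join the cyclobutanone C=O and propyne by oxidative cyclisation (the large ligand pushes the alkyne methyl carbon onto the carbonyl carbon, as in ligand-controlled regiochemistry reversal of nickel-catalysed aldehyde–alkyne couplings), then strain-driven β-carbon elimination of one of the two enantiotopic ring C–C bonds sets C5 and C(sp2)–C(sp3) reductive elimination closes the six-membered ring; the closest known reaction is the zerovalent-nickel-catalysed insertion of internal alkynes into cyclobutanones (two-carbon ring expansion), not yet shown with a terminal alkyne or as an intermolecular enantioselective desymmetrisation.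

Step 3
Reactants: 5 (5R)-2-methyl-5-[1-(trimethylsilyl)ethenyl]cyclohex-2-en-1-one; 6 (E)-2-methylbut-2-enoyl chloride (tigloyl chloride)
Product: 9 (1S,6R)-3-methyl-2-oxo-6-[1-(trimethylsilyl)ethenyl]cyclohex-3-en-1-yl (E)-2-methylbut-2-enoate, via potassium dienolate 7 (not isolated), via potassium alkoxide 8 (not isolated)
Conditions: KN(SiMe3)2 (1.1 equiv), THF, −78 °C; 3-phenyl-2-(phenylsulfonyl)oxaziridine (1.3 equiv), −78 °C; then 6 (1.6 equiv), −78 → 0 °C
Reagents that add atoms: 3-phenyl-2-(phenylsulfonyl)oxaziridine (Davis oxaziridine), O=S(=O)(c1ccccc1)N1OC1c1ccccc1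
Why: Kinetic cross-conjugated enolate formation, Davis oxaziridine α'-hydroxylation on the face anti to the neighbouring C5 substituent (sets C6 trans to C5, also the thermodynamic arrangement) and O-acylation of the alkoxide in the same flask.

Step 4
Reactants: 9 (1S,6R)-3-methyl-2-oxo-6-[1-(trimethylsilyl)ethenyl]cyclohex-3-en-1-yl (E)-2-methylbut-2-enoate
Product: 10 (1S,6R)-6-(1-iodoethenyl)-3-methyl-2-oxocyclohex-3-en-1-yl (E)-2-methylbut-2-enoate
Conditions: N-iodosuccinimide (1.3 equiv), MeCN/ClCH2CN 4:1, 0 → 25 °C, dark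
Reagents that add atoms: N-iodosuccinimide, O=C1CCC(=O)N1I
Why: Iododesilylation (ipso substitution of a 2-silyl-1-alkene through the β-silyl cation) gives the 1-iodovinyl handle; the enone and tiglate alkenes are too electron-poor to react and no stereocenter is touched.

Step 5
Reactants: 10 (1S,6R)-6-(1-iodoethenyl)-3-methyl-2-oxocyclohex-3-en-1-yl (E)-2-methylbut-2-enoate
Product: 11 (1S,2S,6R)-2-hydroxy-6-(1-iodoethenyl)-3-methylcyclohex-3-en-1-yl (E)-2-methylbut-2-enoate
Conditions: NaBH4 (1.0 equiv), CeCl3·7H2O (1.1 equiv), MeOH, −78 °C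
Reagents that add atoms: none
Why: Luche 1,2-reduction; axial hydride delivery gives the equatorial alcohol, cis to the C5 substituent and trans to the tiglate, which is the carbinol configuration needed to direct the epoxidation.

Step 6
Reactants: 11 (1S,2S,6R)-2-hydroxy-6-(1-iodoethenyl)-3-methylcyclohex-3-en-1-yl (E)-2-methylbut-2-enoate
Product: 12 (1R,2R,3S,4R,6S)-2-hydroxy-4-(1-iodoethenyl)-1-methyl-7-oxabicyclo[4.1.0]heptan-3-yl (E)-2-methylbut-2-enoate
Conditions: VO(acac)2 (5 mol%), tBuOOH (1.5 equiv, 5.5 M in decane), CH2Cl2, 0 → 25 °C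
Reagents that add atoms: tert-butyl hydroperoxide, CC(C)(C)OO
Why: Hydroxyl-directed vanadium-catalysed epoxidation of the cyclic allylic alcohol delivers oxygen syn to the OH, setting C2 and C3 with the oxirane cis to the C5 side chain and trans to the tiglate; the vinyl iodide and tiglate alkenes are not allylic alcohols and are left alone.

Step 7
Reactants: 12 (1R,2R,3S,4R,6S)-2-hydroxy-4-(1-iodoethenyl)-1-methyl-7-oxabicyclo[4.1.0]heptan-3-yl (E)-2-methylbut-2-enoate
Product: 13 (1S,3S,4R,6S)-4-(1-iodoethenyl)-1-methyl-2-oxo-7-oxabicyclo[4.1.0]heptan-3-yl (E)-2-methylbut-2-enoate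
Conditions: Dess–Martin periodinane (1.5 equiv), CH2Cl2, 0 → 25 °C
Reagents that add atoms: none
Why: Dess–Martin oxidation of the secondary epoxy alcohol under non-basic conditions gives the α,β-epoxy ketone without epimerising the α-acyloxy center.

Step 8
Reactants: 14 2-methylbut-3-yn-2-ol
Product: 15 3-hydroperoxy-3-methylbut-1-yne
Conditions: H2O2 (50% aq., 3 equiv), H2SO4 (cat.), 0 °C
Reagents that add atoms: hydrogen peroxide, OO
Why: Acid-catalysed perhydrolysis (SN1 substitution through the tertiary propargylic cation) of the alcohol.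

Step 9
Reactants: 15 3-hydroperoxy-3-methylbut-1-yne
Product: 16 3-[(2-methoxypropan-2-yl)peroxy]-3-methylbut-1-yne
Conditions: 2-methoxypropene (1.5 equiv), pyridinium p-toluenesulfonate (2 mol%), CH2Cl2, 0 °C
Reagents that add atoms: 2-methoxypropene, C=C(C)OC
Why: Acid-catalysed addition of the hydroperoxide to the enol ether gives the peroxyketal, which masks the O–O–H group for the metal-mediated steps.

Step 10
Reactants: 16 3-[(2-methoxypropan-2-yl)peroxy]-3-methylbut-1-yne
Product: 17 tributyl{(1E)-3-[(2-methoxypropan-2-yl)peroxy]-3-methylbut-1-en-1-yl}stannane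
Conditions: Bu3SnH (1.1 equiv), PdCl2(PPh3)2 (2 mol%), THF, 0 °C
Reagents that add atoms: tributyltin hydride, CCCC[SnH](CCCC)CCCC
Why: Palladium-catalysed syn-hydrostannation; the bulky tertiary propargylic substituent sends tin to the terminal carbon and gives the E-vinylstannane.

Step 11
Reactants: 13 (1S,3S,4R,6S)-4-(1-iodoethenyl)-1-methyl-2-oxo-7-oxabicyclo[4.1.0]heptan-3-yl (E)-2-methylbut-2-enoate; 17 tributyl{(1E)-3-[(2-methoxypropan-2-yl)peroxy]-3-methylbut-1-en-1-yl}stannane
Product: 18 (1S,3S,4S,6S)-4-{(4E)-5-[(2-methoxypropan-2-yl)peroxy]-5-methyl-3-oxohexa-1,4-dien-2-yl}-1-methyl-2-oxo-7-oxabicyclo[4.1.0]heptan-3-yl (E)-2-methylbut-2-enoate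
Conditions: Pd2(dba)3 (5 mol%), AsPh3 (20 mol%), CO (1 atm), N-methylpyrrolidone, 45 °C
Reagents that add atoms: carbon monoxide, [C-]#[O+]
Why: Carbonylative Stille coupling: oxidative addition of the vinyl iodide to zerovalent palladium, CO insertion and transmetalation/reductive elimination with retention of the E geometry build the cross-conjugated dienone under neutral conditions that peroxyketals are expected to survive; no stereocenter is touched.

Step 12
Reactants: 18 (1S,3S,4S,6S)-4-{(4E)-5-[(2-methoxypropan-2-yl)peroxy]-5-methyl-3-oxohexa-1,4-dien-2-yl}-1-methyl-2-oxo-7-oxabicyclo[4.1.0]heptan-3-yl (E)-2-methylbut-2-enoate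
Product: 19 (1S,3S,4S,6S)-4-[(4E)-5-hydroperoxy-5-methyl-3-oxohexa-1,4-dien-2-yl]-1-methyl-2-oxo-7-oxabicyclo[4.1.0]heptan-3-yl (E)-2-methylbut-2-enoate
Conditions: AcOH/THF/H2O 3:1:1, 25 °C
Reagents that add atoms: none
Why: Mild acid hydrolysis of the peroxyketal (peroxyketal deprotection) frees the hydroperoxide without opening the epoxy ketone or cleaving the tiglate.

## Compound list

1 | 3-oxocyclobutane-1-carboxylic acid | O=C1CC(C1)C(=O)O | starting material
2 | (1-bromoethenyl)trimethylsilane | C=C(Br)[Si](C)(C)C | starting material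
3 | 3-[1-(trimethylsilyl)ethenyl]cyclobutan-1-one | C=C([Si](C)(C)C)C1CC(=O)C1 | intermediate
4 | propyne | CC#C | starting material
5 | (5R)-2-methyl-5-[1-(trimethylsilyl)ethenyl]cyclohex-2-en-1-one | C=C([Si](C)(C)C)[C@@H]1CC=C(C)C(=O)C1 | intermediate
6 | (E)-2-methylbut-2-enoyl chloride (tigloyl chloride) | C/C=C(\C)C(=O)Cl | starting material
7 | potassium (3R)-6-methyl-3-[1-(trimethylsilyl)ethenyl]cyclohexa-1,5-dien-1-olate | C=C([Si](C)(C)C)[C@@H]1CC=C(C)C([O-])=C1.[K+] | intermediate
8 | potassium (1S,6R)-3-methyl-2-oxo-6-[1-(trimethylsilyl)ethenyl]cyclohex-3-en-1-olate | C=C([Si](C)(C)C)[C@@H]1CC=C(C)C(=O)[C@H]1[O-].[K+] | intermediate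
9 | (1S,6R)-3-methyl-2-oxo-6-[1-(trimethylsilyl)ethenyl]cyclohex-3-en-1-yl (E)-2-methylbut-2-enoate | C=C([Si](C)(C)C)[C@@H]1CC=C(C)C(=O)[C@H]1OC(=O)/C(C)=C/C | intermediate
10 | (1S,6R)-6-(1-iodoethenyl)-3-methyl-2-oxocyclohex-3-en-1-yl (E)-2-methylbut-2-enoate | C=C(I)[C@@H]1CC=C(C)C(=O)[C@H]1OC(=O)/C(C)=C/C | intermediate
11 | (1S,2S,6R)-2-hydroxy-6-(1-iodoethenyl)-3-methylcyclohex-3-en-1-yl (E)-2-methylbut-2-enoate | C=C(I)[C@@H]1CC=C(C)[C@H](O)[C@H]1OC(=O)/C(C)=C/C | intermediate
12 | (1R,2R,3S,4R,6S)-2-hydroxy-4-(1-iodoethenyl)-1-methyl-7-oxabicyclo[4.1.0]heptan-3-yl (E)-2-methylbut-2-enoate | C=C(I)[C@@H]1C[C@@H]2O[C@]2(C)[C@H](O)[C@H]1OC(=O)/C(C)=C/C | intermediate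
13 | (1S,3S,4R,6S)-4-(1-iodoethenyl)-1-methyl-2-oxo-7-oxabicyclo[4.1.0]heptan-3-yl (E)-2-methylbut-2-enoate | C=C(I)[C@@H]1C[C@@H]2O[C@]2(C)C(=O)[C@H]1OC(=O)/C(C)=C/C | intermediate
14 | 2-methylbut-3-yn-2-ol | CC(C)(O)C#C | starting material
15 | 3-hydroperoxy-3-methylbut-1-yne | CC(C)(OO)C#C | intermediate
16 | 3-[(2-methoxypropan-2-yl)peroxy]-3-methylbut-1-yne | COC(C)(C)OOC(C)(C)C#C | intermediate
17 | tributyl{(1E)-3-[(2-methoxypropan-2-yl)peroxy]-3-methylbut-1-en-1-yl}stannane | CCCC[Sn](CCCC)(CCCC)/C=C/C(C)(C)OOC(C)(C)OC | intermediate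
18 | (1S,3S,4S,6S)-4-{(4E)-5-[(2-methoxypropan-2-yl)peroxy]-5-methyl-3-oxohexa-1,4-dien-2-yl}-1-methyl-2-oxo-7-oxabicyclo[4.1.0]heptan-3-yl (E)-2-methylbut-2-enoate | C=C(C(=O)/C=C/C(C)(C)OOC(C)(C)OC)[C@@H]1C[C@@H]2O[C@]2(C)C(=O)[C@H]1OC(=O)/C(C)=C/C | intermediate
19 | (1S,3S,4S,6S)-4-[(4E)-5-hydroperoxy-5-methyl-3-oxohexa-1,4-dien-2-yl]-1-methyl-2-oxo-7-oxabicyclo[4.1.0]heptan-3-yl (E)-2-methylbut-2-enoate | C=C(C(=O)/C=C/C(C)(C)OO)[C@@H]1C[C@@H]2O[C@]2(C)C(=O)[C@H]1OC(=O)/C(C)=C/C | target

## Step count and risks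

Total step count: 12 (steps 1–7, 11 and 12 in the main line; steps 8–10 for stannane 17).
Longest linear sequence: 9 steps (1 → 3 → 5 → 9 → 10 → 11 → 12 → 13 → 18 → 19).

**Step 2 (the proposed ring expansion).** Propyne may oligomerise on nickel, insert with the wrong regiochemistry (3-methyl isomer), or give low enantioselectivity. The fallback uses the known Saegusa–Ito one-carbon ring expansion of a cyclopentanone; it sets out from 2, uses commercial cyclopent-2-en-1-one (six non-hydrogen atoms), and comes back to the route at 9. Compound 2 is converted with Mg in THF into [1-(trimethylsilyl)ethenyl]magnesium bromide F1. F1 is added to cyclopent-2-en-1-one under CuBr·SMe2 / Josiphos-type ferrocenyl diphosphine catalysis with Me3SiCl trapping, giving (R)-trimethyl({3-[1-(trimethylsilyl)ethenyl]cyclopent-1-en-1-yl}oxy)silane F2. Rubottom oxidation (mCPBA, NaHCO3, CH2Cl2, −20 °C; then citric acid in MeOH) gives (2S,3R)-2-hydroxy-3-[1-(trimethylsilyl)ethenyl]cyclopentan-1-one F3, with oxygen entering anti to the neighbouring substituent. Acylation with 6 (pyridine, cat. DMAP) gives (1S,5R)-2-oxo-5-[1-(trimethylsilyl)ethenyl]cyclopentyl (E)-2-methylbut-2-enoate F4. Kinetic enolisation on the CH2 side (LiN(SiMe3)2, Me3SiCl, THF, −78 °C) gives (1S,5R)-2-[(trimethylsilyl)oxy]-5-[1-(trimethylsilyl)ethenyl]cyclopent-2-en-1-yl (E)-2-methylbut-2-enoate F5. Ethylidene transfer (Et2Zn, CH3CHI2, CH2Cl2, 0 °C) gives (2S,3R)-6-methyl-1-[(trimethylsilyl)oxy]-3-[1-(trimethylsilyl)ethenyl]bicyclo[3.1.0]hexan-2-yl (E)-2-methylbut-2-enoate F6. FeCl3 in DMF at 0 °C opens the ring-fusion bond to the ring-expanded (1S,6R)-4-chloro-3-methyl-2-oxo-6-[1-(trimethylsilyl)ethenyl]cyclohexyl (E)-2-methylbut-2-enoate F7, and NaOAc in warm MeOH eliminates HCl to give 9. The weak points of this fallback are the enantioselectivity of the copper step with a hindered Grignard reagent and the selectivity for ring-fusion bond cleavage in the methyl-substituted cyclopropane.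

**Step 1 (metallaphotoredox alkenylation).** The unstabilised cyclobutyl radical and the hindered α-silyl vinyl bromide may give a low yield. The fallback sets out from 1 and comes back at 3, using a redox-active ester and an organozinc instead of direct photo-decarboxylation. Acid 1 is condensed with N-hydroxyphthalimide (N,N'-diisopropylcarbodiimide, cat. DMAP, CH2Cl2) to 1,3-dioxoisoindolin-2-yl 3-oxocyclobutane-1-carboxylate F8. Separately, 2 is lithiated (tBuLi, 2 equiv, THF, −78 °C) to [1-(trimethylsilyl)ethenyl]lithium F9 and transmetalated with ZnCl2 to chloro[1-(trimethylsilyl)ethenyl]zinc F10. Nickel-catalysed decarboxylative alkenylation of F8 with F10 (NiCl2·glyme, 2,2'-bipyridine, THF/DMF, 25 °C) gives 3.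

**Step 11 (carbonylative Stille coupling).** The hindered vinyl iodide may couple slowly, direct (non-carbonylative) coupling may compete, and the peroxyketal may not survive palladium and tin. The fallback sets out from 12 and comes back at 19, installing the peroxide after the carbon skeleton is complete. 4-Methylpent-3-enal F11 is made by Dess–Martin oxidation of commercial 4-methylpent-3-en-1-ol. Nozaki–Hiyama–Kishi coupling of 12 with F11 (CrCl2, 4 equiv; NiCl2, 1 mol%; DMSO, 25 °C) gives (1R,2R,3S,4S,6S)-2-hydroxy-4-(3-hydroxy-6-methylhepta-1,5-dien-2-yl)-1-methyl-7-oxabicyclo[4.1.0]heptan-3-yl (E)-2-methylbut-2-enoate F12 as a mixture of carbinol epimers. Dess–Martin oxidation of both secondary alcohols gives (1S,3S,4S,6S)-1-methyl-4-(6-methyl-3-oxohepta-1,5-dien-2-yl)-2-oxo-7-oxabicyclo[4.1.0]heptan-3-yl (E)-2-methylbut-2-enoate F13. A Schenck ene reaction with singlet oxygen (O2, tetraphenylporphyrin, visible light, CH2Cl2, 0 °C) then gives 19 directly. The E tertiary allylic hydroperoxide must be separated from the regioisomeric secondary hydroperoxide, which may be the major product, so this is the weaker end-game.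

## Further compounds

F1 | step 2 | [1-(trimethylsilyl)ethenyl]magnesium bromide | C=C([Mg]Br)[Si](C)(C)C
F2 | step 2 | (R)-trimethyl({3-[1-(trimethylsilyl)ethenyl]cyclopent-1-en-1-yl}oxy)silane | C=C([Si](C)(C)C)[C@@H]1CCC(O[Si](C)(C)C)=C1
F3 | step 2 | (2S,3R)-2-hydroxy-3-[1-(trimethylsilyl)ethenyl]cyclopentan-1-one | C=C([Si](C)(C)C)[C@@H]1CCC(=O)[C@H]1O
F4 | step 2 | (1S,5R)-2-oxo-5-[1-(trimethylsilyl)ethenyl]cyclopentyl (E)-2-methylbut-2-enoate | C=C([Si](C)(C)C)[C@@H]1CCC(=O)[C@H]1OC(=O)/C(C)=C/C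
F5 | step 2 | (1S,5R)-2-[(trimethylsilyl)oxy]-5-[1-(trimethylsilyl)ethenyl]cyclopent-2-en-1-yl (E)-2-methylbut-2-enoate | C=C([Si](C)(C)C)[C@@H]1CC=C(O[Si](C)(C)C)[C@H]1OC(=O)/C(C)=C/C
F6 | step 2 | (2S,3R)-6-methyl-1-[(trimethylsilyl)oxy]-3-[1-(trimethylsilyl)ethenyl]bicyclo[3.1.0]hexan-2-yl (E)-2-methylbut-2-enoate, cyclopropane carbons as a mixture | C=C([Si](C)(C)C)[C@@H]1CC2C(C)C2(O[Si](C)(C)C)[C@H]1OC(=O)/C(C)=C/C
F7 | step 2 | (1S,6R)-4-chloro-3-methyl-2-oxo-6-[1-(trimethylsilyl)ethenyl]cyclohexyl (E)-2-methylbut-2-enoate, mixture at C3 and C4 | C=C([Si](C)(C)C)[C@@H]1CC(Cl)C(C)C(=O)[C@H]1OC(=O)/C(C)=C/C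
F8 | step 1 | 1,3-dioxoisoindolin-2-yl 3-oxocyclobutane-1-carboxylate | O=C1CC(C1)C(=O)ON1C(=O)c2ccccc2C1=O
F9 | step 1 | [1-(trimethylsilyl)ethenyl]lithium | [Li]C(=C)[Si](C)(C)C
F10 | step 1 | chloro[1-(trimethylsilyl)ethenyl]zinc | Cl[Zn]C(=C)[Si](C)(C)C
F11 | step 11 | 4-methylpent-3-enal | CC(C)=CCC=O
F12 | step 11 | (1R,2R,3S,4S,6S)-2-hydroxy-4-(3-hydroxy-6-methylhepta-1,5-dien-2-yl)-1-methyl-7-oxabicyclo[4.1.0]heptan-3-yl (E)-2-methylbut-2-enoate, carbinol epimers | C=C(C(O)CC=C(C)C)[C@@H]1C[C@@H]2O[C@]2(C)[C@H](O)[C@H]1OC(=O)/C(C)=C/C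
F13 | step 11 | (1S,3S,4S,6S)-1-methyl-4-(6-methyl-3-oxohepta-1,5-dien-2-yl)-2-oxo-7-oxabicyclo[4.1.0]heptan-3-yl (E)-2-methylbut-2-enoate | C=C(C(=O)CC=C(C)C)[C@@H]1C[C@@H]2O[C@]2(C)C(=O)[C@H]1OC(=O)/C(C)=C/C
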